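**Plan**

- Retrosynthesis (furofuran numbered as 3,7-dioxabicyclo[3.3.0]octane, guaiacyl at C2, benzofuranyl at C6): the silyl ethers go last; the O7–C8H2 bond is cut to a diol that comes from a γ-lactone (C8=O); the H atoms on C1 and C2 are removed to give an enol ether; the O3–C4H2 bond is then cut by a retro-Cloke–Wilson step to a 1-aroyl-4-aryl-3-oxabicyclo[3.1.0]hexan-2-one. This splits into an arylzinc, diallyl malonate and a (2R,3R)-aryl glycidyl tosylate, whose aryl group is a cis-2,3-dihydrobenzofuran cut at C2–C3 (carbene C–H insertion).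
- Forward order: dihydrobenzofuran, then epoxide, then cyclopropane and γ-lactone in one operation, then the aroyl group, then the first oxolane by rearrangement, hydrogenation, and last the lactone ring is opened by reduction and closed again as the second oxolane.
- Enabling feature: the unit ArC2(–O3)–C1–C5–C4H2 of the first oxolane is a cyclopropyl aryl ketone in disguise (C1, C5, C4 as the three-membered ring, ArC2=O as the ketone). With C8 as a lactone carbonyl, C1 carries two acyl groups and the lactone ring aligns the exocyclic C1–CH2 bond with both carbonyls, so a nucleophile-catalysed Cloke–Wilson rearrangement moves the CH2 from carbon to the ketone oxygen. Direct O-alkylation of a keto ester by the same epoxide would put oxygen on the secondary carbon instead.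
- Stereochemistry: C2/C3 of the dihydrobenzofuran from a chiral dirhodium carboxylate. C6 and C5 from a Sharpless epoxide (retention at the benzylic carbon, inversion at its neighbour in the 3-exo-tet closure, which places the aryl syn to the cyclopropane CH2, that is endo). C1 and C2 by hydrogenation of the bicyclic enol ether from its convex face, which gives the contra-thermodynamic endo aryl. Both oxolane C–O bonds are made at CH2, so no benzylic centre is ionised.

Key step: step 15

Remark: the SMILES is read as the (1S,2S,5S,6S)-furofuran with both aryl groups endo (all four ring hydrogens cis) and a (2S,3S) cis-2,3-dihydrobenzofuran; in step 6 the catalyst enantiomer that gives the (2S,3R) ester is assumed to be Rh2(R-PTTL)4, and Rh2(S-PTTL)4 is taken if the sense proves opposite.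

Abbreviations: ArT = 3-methoxy-4-(triisopropylsilyloxy)phenyl; DHB = (2S,3S)-3-[(tert-butyldimethylsilyloxy)methyl]-7-methoxy-2-ArT-2,3-dihydro-1-benzofuran-5-yl (ArT and CH2O cis).

**Route**

Step 1
Reactants: 1 vanillin
Product: 2 3-methoxy-4-(triisopropylsilyloxy)benzaldehyde
Conditions: TIPSCl, imidazole, DMF, rt
Reagents that add atoms: triisopropylsilyl chloride, CC(C)[Si](Cl)(C(C)C)C(C)C
Why: Imidazole-promoted O-silylation of the phenol gives a silyl ether that should survive the basic steps ahead; no stereocentre is involved.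

Step 2
Reactants: 2 3-methoxy-4-(triisopropylsilyloxy)benzaldehyde
Product: 3 [3-methoxy-4-(triisopropylsilyloxy)phenyl]methanol
Conditions: NaBH4, MeOH, 0 °C
Reagents that add atoms: none
Why: Borohydride reduction of an aryl aldehyde to the benzylic alcohol is routine and leaves the aryl silyl ether intact at 0 °C.

Step 3
Reactants: 3 [3-methoxy-4-(triisopropylsilyloxy)phenyl]methanol; 4 5-iodovanillin (4-hydroxy-3-iodo-5-methoxybenzaldehyde)
Product: 5 3-iodo-5-methoxy-4-(ArT-methoxy)benzaldehyde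
Conditions: PPh3, DIAD, THF, 0 °C → rt
Reagents that add atoms: none
Why: Mitsunobu etherification should work because the phenol of 4 is acidic (formyl and iodo substituents) and the benzylic alcohol is readily activated; the iodide and aldehyde are untouched.

Step 4
Reactants: 5 3-iodo-5-methoxy-4-(ArT-methoxy)benzaldehyde
Product: 6 tert-butyl (E)-3-[3-iodo-5-methoxy-4-(ArT-methoxy)phenyl]prop-2-enoate
Conditions: Ph3P=CHCO2t-Bu, toluene, 80 °C
Reagents that add atoms: tert-butyl (triphenylphosphoranylidene)acetate, CC(C)(C)OC(=O)C=P(c1ccccc1)(c1ccccc1)c1ccccc1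
Why: Wittig olefination with a stabilised ylide should give the E enoate; the tert-butyl ester is chosen so that it can later be told apart from a methyl ester.

Step 5
Reactants: 6 tert-butyl (E)-3-[3-iodo-5-methoxy-4-(ArT-methoxy)phenyl]prop-2-enoate
Product: 7 tert-butyl (E)-3-[3-(1-diazo-2-methoxy-2-oxoethyl)-5-methoxy-4-(ArT-methoxy)phenyl]prop-2-enoate
Conditions: methyl diazoacetate, Pd(PPh3)4 (5 mol %), Ag2CO3 (0.5 equiv), Et3N, toluene, rt
Reagents that add atoms: methyl diazoacetate, COC(=O)C=[N+]=[N-]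
Why: Palladium-catalysed cross-coupling of an aryl iodide with an acceptor diazo compound (C–H arylation with retention of the diazo group) should install the aryldiazoacetate directly at room temperature, where the enoate does not enter a Heck reaction.

Step 6
Reactants: 7 tert-butyl (E)-3-[3-(1-diazo-2-methoxy-2-oxoethyl)-5-methoxy-4-(ArT-methoxy)phenyl]prop-2-enoate
Product: 8 methyl (2S,3R)-5-[(E)-3-tert-butoxy-3-oxoprop-1-enyl]-7-methoxy-2-ArT-2,3-dihydro-1-benzofuran-3-carboxylate (2,3-cis)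
Conditions: Rh2(R-PTTL)4 (1 mol %), toluene, −60 °C
Reagents that add atoms: none
Why: Intramolecular 1,5 C–H insertion of the dirhodium carbene into the electron-rich benzylic ether C–H bond (Hashimoto-type dihydrobenzofuran synthesis) should close the ring; cis is the kinetic outcome of the insertion and the chiral phthaloyl-tert-leucinate ligands set the absolute configuration of both new centres.

Step 7
Reactants: 8 methyl (2S,3R)-5-[(E)-3-tert-butoxy-3-oxoprop-1-enyl]-7-methoxy-2-ArT-2,3-dihydro-1-benzofuran-3-carboxylate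
Product: 9 tert-butyl (E)-3-[(2S,3S)-3-(hydroxymethyl)-7-methoxy-2-ArT-2,3-dihydro-1-benzofuran-5-yl]prop-2-enoate
Conditions: LiBH4, THF, 0 °C → rt
Reagents that add atoms: none
Why: Chemoselective borohydride reduction of the methyl ester in the presence of the hindered tert-butyl enoate removes the epimerisable ester at once, and the weakly basic reagent should leave the cis C3 centre unchanged.

Step 8
Reactants: 9 tert-butyl (E)-3-[(2S,3S)-3-(hydroxymethyl)-7-methoxy-2-ArT-2,3-dihydro-1-benzofuran-5-yl]prop-2-enoate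
Product: 10 tert-butyl (E)-3-(DHB)prop-2-enoate
Conditions: TBSCl, imidazole, DMF, rt
Reagents that add atoms: tert-butyldimethylsilyl chloride, CC(C)(C)[Si](C)(C)Cl
Why: Silylation of the primary alcohol is routine and keeps it out of the later sulfonylation steps.

Step 9
Reactants: 10 tert-butyl (E)-3-(DHB)prop-2-enoate
Product: 11 (E)-3-(DHB)prop-2-en-1-ol
Conditions: i-Bu2AlH (DIBAL-H), CH2Cl2, −78 → 0 °C; Rochelle salt work-up
Reagents that add atoms: none
Why: 1,2-Reduction of the enoate by DIBAL-H gives the E allylic alcohol needed for a directed epoxidation; silyl ethers are stable at this temperature.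

Step 10
Reactants: 11 (E)-3-(DHB)prop-2-en-1-ol
Product: 13 [(2R,3R)-3-(DHB)oxiran-2-yl]methyl 4-methylbenzenesulfonate, via epoxy alcohol 12 (not isolated)
Conditions: Ti(OiPr)4 (10 mol %), D-(−)-diisopropyl tartrate (12 mol %), t-BuOOH, 4 Å sieves, CH2Cl2, −20 °C; P(OMe)3; then TsCl, Et3N, DMAP (cat.), −10 °C
Reagents that add atoms: tert-butyl hydroperoxide, CC(C)(C)OO; 4-methylbenzenesulfonyl chloride, Cc1ccc(cc1)S(Cl)(=O)=O
Why: Sharpless asymmetric epoxidation of the E allylic alcohol with the D-(−)-tartrate should give the (2R,3R)-epoxide by reagent control (the remote dihydrobenzofuran centres are spectators), and tosylation in the same flask avoids handling the acid-labile electron-rich aryl glycidol.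

Step 11
Reactants: 13 [(2R,3R)-3-(DHB)oxiran-2-yl]methyl 4-methylbenzenesulfonate
Product: 16 allyl (1S,4S,5R)-4-(DHB)-2-oxo-3-oxabicyclo[3.1.0]hexane-1-carboxylate (DHB syn to the cyclopropane CH2), via epoxy malonate 14 (not isolated), via cyclopropyl carbinolate 15 (not isolated)
Conditions: diallyl malonate, NaH (2.2 equiv), THF, 0 → 60 °C
Reagents that add atoms: diallyl malonate, C=CCOC(=O)CC(=O)OCC=C
Why: In this malonate/epihalohydrin-type cyclopropanation, sodium malonate displaces the primary tosylate (SN2), the second enolate opens the epoxide at the adjacent carbon by 3-exo-tet closure with inversion there and retention at the benzylic carbon, and the freed benzylic alkoxide lactonises onto the cis ester, so the trans epoxide is translated stereospecifically into the lactone with the aryl group syn to the cyclopropane CH2.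

Step 12
Reactants: 16 allyl (1S,4S,5R)-4-(DHB)-2-oxo-3-oxabicyclo[3.1.0]hexane-1-carboxylate
Product: 17 (1S,4S,5R)-4-(DHB)-2-oxo-3-oxabicyclo[3.1.0]hexane-1-carboxylic acid
Conditions: Pd(PPh3)4 (5 mol %), HCO2H, Et3N, THF, rt
Reagents that add atoms: none
Why: Palladium-catalysed allyl ester cleavage with formate as the hydride donor (Tsuji deallylation) is neutral and uses no nucleophile that could open the activated cyclopropane or the lactone.

Step 13
Reactants: 18 4-bromo-2-methoxyphenol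
Product: 19 (4-bromo-2-methoxyphenoxy)triisopropylsilane
Conditions: TIPSCl, imidazole, DMF, rt
Reagents that add atoms: triisopropylsilyl chloride, CC(C)[Si](Cl)(C(C)C)C(C)C
Why: Routine phenol silylation gives the same protecting group as on the other phenol, so that one fluoride treatment clears all silyl groups at the end.

Step 14
Reactants: 17 (1S,4S,5R)-4-(DHB)-2-oxo-3-oxabicyclo[3.1.0]hexane-1-carboxylic acid; 19 (4-bromo-2-methoxyphenoxy)triisopropylsilane
Product: 23 (1S,4S,5R)-1-(ArT-carbonyl)-4-(DHB)-3-oxabicyclo[3.1.0]hexan-2-one, via acid chloride 20 (not isolated), via aryllithium 21 (not isolated), via arylzinc chloride 22 (not isolated)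
Conditions: 17, 1-chloro-N,N,2-trimethylprop-1-en-1-amine, CH2Cl2, 0 °C; 19, n-BuLi, THF, −78 °C, then ZnCl2; combine, Pd(PPh3)4 (5 mol %), THF, 0 °C → rt
Reagents that add atoms: none
Why: Neutral acid chloride formation followed by Negishi acylation with the arylzinc chloride should give the aryl ketone without over-addition and without attack on the lactone or the cyclopropane; no stereocentre is touched.

Step 15
Reactants: 23 (1S,4S,5R)-1-(ArT-carbonyl)-4-(DHB)-3-oxabicyclo[3.1.0]hexan-2-one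
Product: 25 (5S,6S)-2-ArT-6-(DHB)-3,7-dioxabicyclo[3.3.0]oct-1-en-8-one, via ammonium enolate 24 (not isolated)
Conditions: DABCO (30 mol %), dry DMSO, 100 °C
Reagents that add atoms: none
Why: DABCO attacks the cyclopropane CH2 (C6 of the bicyclohexanone) in an SN2 homo-conjugate opening that breaks the exocyclic C1–C6 bond and gives the ammonium enolate 24 of a β-keto lactone, whose ketone oxygen then displaces DABCO at the same CH2 to give the cyclic enol ether. The closest known reaction type is the amine-catalysed Cloke–Wilson rearrangement of 1-acylcyclopropane-1-carboxylates to 4,5-dihydrofuran-3-carboxylates. The new oxolene ring is closed in the 5-exo-tet mode. No stereocentre is created: the quaternary carbon becomes trigonal, the CH next to the CH2 is not touched, and the benzylic lactone carbon should keep its configuration because no acid is present. The step needs the C1–C6 bond and not the ring-fusion C1–C5 bond to break, and oxygen and not carbon to be alkylated; the lactone ring holds its carbonyl π system parallel to the exocyclic C1–C6 bond only, the CH2 is the least hindered carbon and cleavage of C1–C5 would lead to a bridgehead alkene. C-alkylation only returns 23 and the lactone oxygen cannot reach the CH2, so the equilibrium should drain to the strain-free vinylogous carbonate 25.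

Step 16
Reactants: 25 (5S,6S)-2-ArT-6-(DHB)-3,7-dioxabicyclo[3.3.0]oct-1-en-8-one
Product: 26 (1R,2S,5S,6S)-2-ArT-6-(DHB)-3,7-dioxabicyclo[3.3.0]octan-8-one (both aryl groups endo)
Conditions: H2 (4 atm), 5 % Rh/Al2O3, EtOAc, rt
Reagents that add atoms: none
Why: Heterogeneous syn hydrogenation of the strained tetrasubstituted β-alkoxy acrylate on rhodium, which spares benzylic C–O bonds, should deliver both hydrogens to the convex face of the bicycle, cis to the existing ring-fusion hydrogen and away from the endo DHB group; this fixes C1 and places ArT endo at C2.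

Step 17
Reactants: 26 (1R,2S,5S,6S)-2-ArT-6-(DHB)-3,7-dioxabicyclo[3.3.0]octan-8-one
Product: 27 (S)-(DHB)[(3S,4S,5S)-4-(hydroxymethyl)-5-ArT-oxolan-3-yl]methanol
Conditions: LiBH4, THF, 0 °C → rt
Reagents that add atoms: none
Why: Borohydride reduction of the γ-lactone to the 1,4-diol is too weakly basic to trigger retro-oxa-Michael opening next to the carbonyl, so all four centres should be kept.

Step 18
Reactants: 27 (S)-(DHB)[(3S,4S,5S)-4-(hydroxymethyl)-5-ArT-oxolan-3-yl]methanol
Product: 29 (1S,2S,5S,6S)-2-ArT-6-(DHB)-3,7-dioxabicyclo[3.3.0]octane, via primary mesylate 28 (not isolated)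
Conditions: MsCl (1.05 equiv), pyridine, 0 → 40 °C
Reagents that add atoms: none
Why: Selective mesylation of the primary alcohol followed by 5-exo-tet Williamson closure by the secondary benzylic hydroxyl forms the second oxolane at CH2, so the benzylic centre is retained and the endo aryl is preserved.

Step 19
Reactants: 29 (1S,2S,5S,6S)-2-ArT-6-(DHB)-3,7-dioxabicyclo[3.3.0]octane
Product: 30 CNP0303197.1
Conditions: Bu4NF, AcOH, THF, 0 °C → rt
Reagents that add atoms: none
Why: Buffered fluoride desilylation removes the two aryl triisopropylsilyl ethers and the primary tert-butyldimethylsilyl ether under conditions that cannot ionise or epimerise the endo benzylic ethers.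

**Compound list**

1 | vanillin (4-hydroxy-3-methoxybenzaldehyde) | COc1cc(C=O)ccc1O | starting material
2 | 3-methoxy-4-(triisopropylsilyloxy)benzaldehyde | COc1cc(C=O)ccc1O[Si](C(C)C)(C(C)C)C(C)C | intermediate
3 | [3-methoxy-4-(triisopropylsilyloxy)phenyl]methanol | COc1cc(CO)ccc1O[Si](C(C)C)(C(C)C)C(C)C | intermediate
4 | 5-iodovanillin (4-hydroxy-3-iodo-5-methoxybenzaldehyde) | COc1cc(C=O)cc(I)c1O | starting material
5 | 3-iodo-5-methoxy-4-(ArT-methoxy)benzaldehyde | COc1cc(C=O)cc(I)c1OCc1ccc(O[Si](C(C)C)(C(C)C)C(C)C)c(OC)c1 | intermediate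
6 | tert-butyl (E)-3-[3-iodo-5-methoxy-4-(ArT-methoxy)phenyl]prop-2-enoate | COc1cc(/C=C/C(=O)OC(C)(C)C)cc(I)c1OCc1ccc(O[Si](C(C)C)(C(C)C)C(C)C)c(OC)c1 | intermediate
7 | tert-butyl (E)-3-[3-(1-diazo-2-methoxy-2-oxoethyl)-5-methoxy-4-(ArT-methoxy)phenyl]prop-2-enoate | COc1cc(/C=C/C(=O)OC(C)(C)C)cc(C(=[N+]=[N-])C(=O)OC)c1OCc1ccc(O[Si](C(C)C)(C(C)C)C(C)C)c(OC)c1 | intermediate
8 | methyl (2S,3R)-5-[(E)-3-tert-butoxy-3-oxoprop-1-enyl]-7-methoxy-2-ArT-2,3-dihydro-1-benzofuran-3-carboxylate (2,3-cis) | CC(C)(C)OC(=O)/C=C/c1cc(OC)c2c(c1)[C@@H](C(=O)OC)[C@@H](c1ccc(O[Si](C(C)C)(C(C)C)C(C)C)c(OC)c1)O2 | intermediate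
9 | tert-butyl (E)-3-[(2S,3S)-3-(hydroxymethyl)-7-methoxy-2-ArT-2,3-dihydro-1-benzofuran-5-yl]prop-2-enoate | CC(C)(C)OC(=O)/C=C/c1cc(OC)c2c(c1)[C@@H](CO)[C@@H](c1ccc(O[Si](C(C)C)(C(C)C)C(C)C)c(OC)c1)O2 | intermediate
10 | tert-butyl (E)-3-(DHB)prop-2-enoate | CC(C)(C)OC(=O)/C=C/c1cc(OC)c2c(c1)[C@@H](CO[Si](C)(C)C(C)(C)C)[C@@H](c1ccc(O[Si](C(C)C)(C(C)C)C(C)C)c(OC)c1)O2 | intermediate
11 | (E)-3-(DHB)prop-2-en-1-ol | OC/C=C/c1cc(OC)c2c(c1)[C@@H](CO[Si](C)(C)C(C)(C)C)[C@@H](c1ccc(O[Si](C(C)C)(C(C)C)C(C)C)c(OC)c1)O2 | intermediate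
12 | [(2R,3R)-3-(DHB)oxiran-2-yl]methanol (trans epoxide) | OC[C@H]1O[C@@H]1c1cc(OC)c2c(c1)[C@@H](CO[Si](C)(C)C(C)(C)C)[C@@H](c1ccc(O[Si](C(C)C)(C(C)C)C(C)C)c(OC)c1)O2 | intermediate
13 | [(2R,3R)-3-(DHB)oxiran-2-yl]methyl 4-methylbenzenesulfonate | Cc1ccc(cc1)S(=O)(=O)OC[C@H]1O[C@@H]1c1cc(OC)c2c(c1)[C@@H](CO[Si](C)(C)C(C)(C)C)[C@@H](c1ccc(O[Si](C(C)C)(C(C)C)C(C)C)c(OC)c1)O2 | intermediate
14 | diallyl 2-{[(2R,3R)-3-(DHB)oxiran-2-yl]methyl}propanedioate | C=CCOC(=O)C(C[C@H]1O[C@@H]1c1cc(OC)c2c(c1)[C@@H](CO[Si](C)(C)C(C)(C)C)[C@@H](c1ccc(O[Si](C(C)C)(C(C)C)C(C)C)c(OC)c1)O2)C(=O)OCC=C | intermediate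
15 | sodium alkoxide of diallyl (2R)-2-[(S)-hydroxy(DHB)methyl]cyclopropane-1,1-dicarboxylate | C=CCOC(=O)C1(C(=O)OCC=C)C[C@H]1[C@@H](c1cc(OC)c2c(c1)[C@@H](CO[Si](C)(C)C(C)(C)C)[C@@H](c1ccc(O[Si](C(C)C)(C(C)C)C(C)C)c(OC)c1)O2)[O-].[Na+] | intermediate
16 | allyl (1S,4S,5R)-4-(DHB)-2-oxo-3-oxabicyclo[3.1.0]hexane-1-carboxylate (DHB syn to the cyclopropane CH2) | C=CCOC(=O)[C@]12C[C@H]1[C@@H](c1cc(OC)c3c(c1)[C@@H](CO[Si](C)(C)C(C)(C)C)[C@@H](c1ccc(O[Si](C(C)C)(C(C)C)C(C)C)c(OC)c1)O3)OC2=O | intermediate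
17 | (1S,4S,5R)-4-(DHB)-2-oxo-3-oxabicyclo[3.1.0]hexane-1-carboxylic acid | OC(=O)[C@]12C[C@H]1[C@@H](c1cc(OC)c3c(c1)[C@@H](CO[Si](C)(C)C(C)(C)C)[C@@H](c1ccc(O[Si](C(C)C)(C(C)C)C(C)C)c(OC)c1)O3)OC2=O | intermediate
18 | 4-bromo-2-methoxyphenol | COc1cc(Br)ccc1O | starting material
19 | (4-bromo-2-methoxyphenoxy)triisopropylsilane | COc1cc(Br)ccc1O[Si](C(C)C)(C(C)C)C(C)C | intermediate
20 | acid chloride of 17 (same configuration of the bicycle) | ClC(=O)[C@]12C[C@H]1[C@@H](c1cc(OC)c3c(c1)[C@@H](CO[Si](C)(C)C(C)(C)C)[C@@H](c1ccc(O[Si](C(C)C)(C(C)C)C(C)C)c(OC)c1)O3)OC2=O | intermediate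
21 | [3-methoxy-4-(triisopropylsilyloxy)phenyl]lithium | COc1cc([Li])ccc1O[Si](C(C)C)(C(C)C)C(C)C | intermediate
22 | [3-methoxy-4-(triisopropylsilyloxy)phenyl]zinc chloride | COc1cc([Zn]Cl)ccc1O[Si](C(C)C)(C(C)C)C(C)C | intermediate
23 | (1S,4S,5R)-1-(ArT-carbonyl)-4-(DHB)-3-oxabicyclo[3.1.0]hexan-2-one | COc1cc(ccc1O[Si](C(C)C)(C(C)C)C(C)C)C(=O)[C@]12C[C@H]1[C@@H](c1cc(OC)c3c(c1)[C@@H](CO[Si](C)(C)C(C)(C)C)[C@@H](c1ccc(O[Si](C(C)C)(C(C)C)C(C)C)c(OC)c1)O3)OC2=O | intermediate
24 | zwitterion: enolate of the (4S,5S)-3-(ArT-carbonyl)-5-(DHB)-γ-butyrolactone that carries a (1-azonia-4-azabicyclo[2.2.2]octan-1-yl)methyl group at C4 | COc1cc(ccc1O[Si](C(C)C)(C(C)C)C(C)C)C([O-])=C1C(=O)O[C@H](c2cc(OC)c3c(c2)[C@@H](CO[Si](C)(C)C(C)(C)C)[C@@H](c2ccc(O[Si](C(C)C)(C(C)C)C(C)C)c(OC)c2)O3)[C@@H]1C[N+]12CCN(CC1)CC2 | intermediate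
25 | (5S,6S)-2-ArT-6-(DHB)-3,7-dioxabicyclo[3.3.0]oct-1-en-8-one | COc1cc(ccc1O[Si](C(C)C)(C(C)C)C(C)C)C1=C2C(=O)O[C@H](c3cc(OC)c4c(c3)[C@@H](CO[Si](C)(C)C(C)(C)C)[C@@H](c3ccc(O[Si](C(C)C)(C(C)C)C(C)C)c(OC)c3)O4)[C@@H]2CO1 | intermediate
26 | (1R,2S,5S,6S)-2-ArT-6-(DHB)-3,7-dioxabicyclo[3.3.0]octan-8-one (both aryl groups endo) | COc1cc(ccc1O[Si](C(C)C)(C(C)C)C(C)C)[C@H]1OC[C@@H]2[C@H]1C(=O)O[C@@H]2c1cc(OC)c2c(c1)[C@@H](CO[Si](C)(C)C(C)(C)C)[C@@H](c1ccc(O[Si](C(C)C)(C(C)C)C(C)C)c(OC)c1)O2 | intermediate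
27 | (S)-(DHB)[(3S,4S,5S)-4-(hydroxymethyl)-5-ArT-oxolan-3-yl]methanol (all three ring substituents cis) | COc1cc(ccc1O[Si](C(C)C)(C(C)C)C(C)C)[C@H]1OC[C@@H]([C@H](O)c2cc(OC)c3c(c2)[C@@H](CO[Si](C)(C)C(C)(C)C)[C@@H](c2ccc(O[Si](C(C)C)(C(C)C)C(C)C)c(OC)c2)O3)[C@H]1CO | intermediate
28 | primary methanesulfonate of 27 | COc1cc(ccc1O[Si](C(C)C)(C(C)C)C(C)C)[C@H]1OC[C@@H]([C@H](O)c2cc(OC)c3c(c2)[C@@H](CO[Si](C)(C)C(C)(C)C)[C@@H](c2ccc(O[Si](C(C)C)(C(C)C)C(C)C)c(OC)c2)O3)[C@H]1COS(C)(=O)=O | intermediate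
29 | (1S,2S,5S,6S)-2-ArT-6-(DHB)-3,7-dioxabicyclo[3.3.0]octane (tris-silyl ether of the target) | COc1cc(ccc1O[Si](C(C)C)(C(C)C)C(C)C)[C@H]1OC[C@@H]2[C@H]1CO[C@@H]2c1cc(OC)c2c(c1)[C@@H](CO[Si](C)(C)C(C)(C)C)[C@@H](c1ccc(O[Si](C(C)C)(C(C)C)C(C)C)c(OC)c1)O2 | intermediate
30 | CNP0303197.1: 4-[(1S,2S,5S,6S)-6-[(2S,3S)-2-(4-hydroxy-3-methoxyphenyl)-3-(hydroxymethyl)-7-methoxy-2,3-dihydro-1-benzofuran-5-yl]-3,7-dioxabicyclo[3.3.0]octan-2-yl]-2-methoxyphenol | COc1cc([C@H]2OC[C@@H]3[C@H]2CO[C@@H]3c2cc(OC)c3c(c2)[C@@H](CO)[C@@H](c2ccc(O)c(OC)c2)O3)ccc1O | target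

**Count and risks**

Total steps: 19. Longest linear sequence: 18 steps (vanillin 1 to 30 through steps 1–12 and 14–19).

Steps most likely to fail:

1. Step 15. The amine may turn over too slowly at a temperature that the benzylic lactone C–O bond tolerates, or it may open the lactone at its benzylic carbon so that this centre loses its configuration. The fallback sets out from 23 and comes back at 26. The ketone of 23 is reduced under reagent control (2-methyl-CBS-oxazaborolidine, BH3·SMe2, THF, −20 °C, catalyst enantiomer chosen for the R carbinol) to the cyclopropyl carbinol F1. MgI2 in THF at rt opens the activated cyclopropane of F1 at its CH2 by homo-conjugate addition of iodide and gives the α-(hydroxybenzyl)-β-(iodomethyl) lactone F2, whose lactone α-carbon is enolisable. Ag2CO3 in MeCN then closes the oxolane by 5-exo-tet etherification of the epimer that has the two arms cis, which should give 26. The O–CH2 bond is then made at the alcohol oxidation level, and the ArCH–O centre comes from the ketone reduction and not from a hydrogenation.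

2. Step 16. Hydrogenolysis of the benzylic lactone C–O bond or of the new benzylic ether may occur at the metal surface, or uptake by the tetrasubstituted alkene may be so slow that an arene is saturated. The fallback sets out from 25 and comes back at 26 by copper hydride conjugate reduction (Cu(OAc)2, 1,2-bis(diphenylphosphino)benzene, polymethylhydrosiloxane, t-BuOH, toluene, rt). Hydride should go to the aryl-bearing β-carbon from the convex face and the enolate is protonated at the ring fusion, which can only give the cis-fused lactone. No new compound is made on this path (F0).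

3. Step 10. The electron-rich aryl epoxide may be opened at its benzylic carbon by the titanium alkoxide medium or during sulfonylation, and in step 11 the malonate may attack that carbon. The fallback sets out from 11 and comes back at 14. Alcohol 11 is converted (CBr4, PPh3, CH2Cl2, 0 °C) into the cinnamyl bromide F3, which alkylates sodium diallyl malonate (NaH, THF, 0 °C) to give the diallyl cinnamylmalonate F4. Shi epoxidation of the E alkene (D-fructose-derived ketone, Oxone (2KHSO5·KHSO4·K2SO4), K2CO3 buffer, MeCN/dimethoxymethane/H2O, 0 °C) should give the (2R,3R)-epoxide 14 under basic conditions. Compound 14 is then isolated and closed to 16 with NaH as in step 11.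

Further compounds
F1 | step 15 | (1S,4S,5R)-1-[(R)-hydroxy(ArT)methyl]-4-(DHB)-3-oxabicyclo[3.1.0]hexan-2-one | COc1cc(ccc1O[Si](C(C)C)(C(C)C)C(C)C)[C@@H](O)[C@]12C[C@H]1[C@@H](c1cc(OC)c3c(c1)[C@@H](CO[Si](C)(C)C(C)(C)C)[C@@H](c1ccc(O[Si](C(C)C)(C(C)C)C(C)C)c(OC)c1)O3)OC2=O
F2 | step 15 | 3-[(S)-hydroxy(ArT)methyl]-4-(iodomethyl)-5-(DHB)oxolan-2-one, drawn as the 3,4-cis epimer that cyclises (C3 equilibrates) | COc1cc(ccc1O[Si](C(C)C)(C(C)C)C(C)C)[C@@H](O)[C@@H]1C(=O)O[C@H](c2cc(OC)c3c(c2)[C@@H](CO[Si](C)(C)C(C)(C)C)[C@@H](c2ccc(O[Si](C(C)C)(C(C)C)C(C)C)c(OC)c2)O3)[C@@H]1CI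
F0 | step 16 | none | none
F3 | step 10 | (E)-3-(DHB)prop-2-enyl bromide | BrC/C=C/c1cc(OC)c2c(c1)[C@@H](CO[Si](C)(C)C(C)(C)C)[C@@H](c1ccc(O[Si](C(C)C)(C(C)C)C(C)C)c(OC)c1)O2
F4 | step 10 | diallyl 2-[(E)-3-(DHB)prop-2-enyl]propanedioate | C=CCOC(=O)C(C/C=C/c1cc(OC)c2c(c1)[C@@H](CO[Si](C)(C)C(C)(C)C)[C@@H](c1ccc(O[Si](C(C)C)(C(C)C)C(C)C)c(OC)c1)O2)C(=O)OCC=C
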